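The readings were generated by integration with constants of no real substance, and the scatter is random.

A small charge of starting material, 0.32 M, went into the flasks below, and I had to say how much intermediate each held at 2.5 d. It was less than Monday's 0.64 M and more than Sunday's 0.21 M.

| flask | starting material | coupling partner | second reagent | remark | time |
|---|---|---|---|---|---|
| Sunday's | 0.21 M | 1.5 equiv (in portions, 2) | 3 equiv | run made earlier; portions every 15 h |  |
| Monday's | 0.64 M | 1.5 equiv (in portions, 2) | 3 equiv | run made earlier; portions every 15 h |  |
| north-east | 0.32 M | 1.50 equiv (in portions, 2) | 4.50 equiv | the portions of coupling partner follow each other after 15 h, the first at the start | 2.5 d |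
| south-east | 0.32 M | 1.50 equiv (in portions, 2) | 3.00 equiv | the portions of coupling partner follow each other after 15 h, the first at the start | 2.5 d |
| east | 0.32 M | 1.50 equiv (in portions, 2) | 6.00 equiv | the portions of coupling partner follow each other after 15 h, the first at the start | 2.5 d |
| north-west | 0.32 M | 1.50 equiv (in portions, 2) | 9.00 equiv | the portions of coupling partner follow each other after 15 h, the first at the start | 2.5 d |

| run | time / h | intermediate / % | target / % |
|---|---|---|---|
| Sunday's | 3.00 | 6.3 | 0 |
| Sunday's | 10.0 | 16.4 | 1.2 |
| Sunday's | 15.0 | 21.8 | 2.3 |
| Sunday's | 25.0 | 36.8 | 6.9 |
| Sunday's | 40.0 | 44.6 | 15.0 |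
| Monday's | 8.00 | 26.7 | 5.7 |
| Monday's | 15.0 | 29.1 | 13.6 |
| Monday's | 20.0 | 37.4 | 20.0 |
| Monday's | 30.0 | 33.8 | 35.3 |
| Monday's | 40.0 | 26.9 | 45.4 |

(each reading ± 0.5 percentage points)



- ranking by amount of intermediate, in percent of the starting material charged, from high to low, at 2.5 d (north-east / south-east / east / north-west)
- the amount of intermediate, in percent of the starting material charged of the flask you put first, at 2.5 d
- the amount of intermediate, in percent of the starting material charged of the flask you put last, at 2.5 d

I went through the earlier runs in slow motion. In the first hours intermediate appeared before target: Sunday's read 6.3 % at 3.00 h, with target at 0 %. The second portion came at 15 h, and Monday's intermediate then gave its highest reading, 37.4 % at 20.0 h. By 40.0 h it had fallen to 26.9 %, while target had climbed to 45.4 %, so the two together read 72.3 %.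

That late stretch looked to me like decay, so I read a decay constant from it, as the target gained per hour over the mean intermediate, between 20.0 h and 40.0 h:

k(Monday) = 0.0385 /h

I took second reagent as constant at its charge, a pseudo-first-order drain, and divided by Monday's 1.92 M. This gave the drain constant, the decay rate of intermediate per unit of second reagent:

k_d = 0.0201 /M/h

The survival s is the share of material that has reached intermediate and is still there, reckoned as if it were all born at one moment and second reagent stayed at its charge:

s = I/(I + target) = exp(−k_d · c(second reagent) · a)

For the age a I assumed a rough mean birth at the second portion, so a = 45.0 h. This gave s = 42.0 % in south-east and 7.43 % in north-west. Taking Monday's sum, read in another flask at 40.0 h, as a rough stand-in for the share that had passed through, I reckoned 30.4 % of intermediate in south-east and 5.37 % in north-west.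

The forecast ranked south-east > north-east > east > north-west, with 36 % first (31 % to 41 %) and 7.5 % last (4 % to 13 %), holding that “more second reagent drains intermediate faster and also cuts its supply”. My s falls as second reagent rises, so my order was the same, but my figures were lower.

The flasks gave south-east > north-east > east > north-west, with 34.6 % in south-east and 4.89 % in north-west, both inside the forecast's ranges.

    starting material + coupling partner → intermediate (k = 4.19 × 10⁻⁵ /M/s)
    second reagent + intermediate → target (k = 6.40 × 10⁻⁶ /M/s)
    starting material + second reagent → side product (k = 3.23 × 10⁻⁶ /M/s)

In north-west, intermediate over intermediate plus target came to 9.28 % at 2.50 d, against my s of 7.43 %. For a neighbour of north-west, charged with 2.20 equiv of second reagent and otherwise held, the same line with k_d = 0.0201 /M/h gave s = 53.0 %. That neighbour's flask gave a ratio of 58.0 %, from target at 32.4 % and intermediate at 44.7 % at its end.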